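**Retrosynthetic overview**
1. Target ⇐ desilylation and oxidative γ-lactonisation (C12 alcohol oxidised and closed onto O-6) of a 10-membered 6,12-diol; the lactone ring is formed last, as in costunolide biosynthesis.
2. The 10-membered carbocycle is formed first by a cyclase-like C6–C7 closure: an intramolecular carbonyl-ene (Prins-type) attack of the 7(11)-alkene of an acyclic farnesane-type trienal on its C6 enal, with loss of a C13 hydrogen.
3. Acyclic trienal ⇐ vinylogous Mukaiyama aldol (C2–C3, sets C2) between the silyl dienol ether of 3-methylbut-2-enal and a (Z)-enal carrying C8-OSi and the C9 angelate.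
4. (Z)-Enal ⇐ ring opening (Weinreb aminolysis with in-flask angeloylation, then reduction) of a 4-methylbutenolide that locks the 1(10)-Z alkene; butenolide ⇐ asymmetric vinylogous aldol (C8–C9, sets C8 and C9) of 4-methyl-2-silyloxyfuran with a (Z)-C5 enal.
5. Both C5 partners come from 4-methylfuran-2(5H)-one; the remaining carbons come from 3-methylbut-2-enal and angelic anhydride.

Assumptions: germacrane numbering is used (lactone C12–O–C6; target = (2S,6R,7R,8R,9R), 1(10)Z,4E, angelate = (Z)-2-methylbut-2-enoate); the facial sense of the two chiral Lewis acids in steps 4 and 9 is taken as written, and the enantiomeric ligand would be used if it proved opposite.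

**Route**

Step 1
Reactants: 1 4-methylfuran-2(5H)-one
Product: 3 (Z)-N-methoxy-N,3-dimethyl-4-(triethylsilyloxy)but-2-enamide, via hydroxy Weinreb amide 2 (not isolated)
Conditions: AlMe3, MeNH(OMe)·HCl, CH2Cl2, 0 °C to rt; then 2,6-lutidine, Et3SiOTf, −78 to 0 °C
Reagents that add atoms: N,O-dimethylhydroxylamine hydrochloride, CNOC.Cl; triethylsilyl triflate, CC[Si](CC)(CC)OS(=O)(=O)C(F)(F)F
Why: Lactone aminolysis by the aluminium amide (Weinreb amide formation) opens the ring without touching the Z-alkene, and silylation of the aluminium alkoxide in the same flask stops relactonisation.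

Step 2
Reactants: 3 (Z)-N-methoxy-N,3-dimethyl-4-(triethylsilyloxy)but-2-enamide
Product: 4 (Z)-3-methyl-4-(triethylsilyloxy)but-2-enal
Conditions: i-Bu2AlH, THF, −78 °C
Reagents that add atoms: none
Why: Weinreb amide reduction: the chelated aluminium hemiaminal survives until work-up, so the (Z)-enal is released without over-reduction.

Step 3
Reactants: 1 4-methylfuran-2(5H)-one
Product: 5 4-methyl-2-(trimethylsilyloxy)furan
Conditions: Me3SiOTf, Et3N, Et2O, 0 °C
Reagents that add atoms: trimethylsilyl triflate, C[Si](C)(C)OS(=O)(=O)C(F)(F)F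
Why: Soft enolisation of the butenolide at C5 gives the aromatic 2-silyloxyfuran, the dienolate equivalent for a vinylogous aldol.

Step 4
Reactants: 4 (Z)-3-methyl-4-(triethylsilyloxy)but-2-enal; 5 4-methyl-2-(trimethylsilyloxy)furan
Product: 7 (R)-5-[(1R,2Z)-1-hydroxy-3-methyl-4-(triethylsilyloxy)but-2-en-1-yl]-4-methylfuran-2(5H)-one, via O-trimethylsilyl aldol adduct 6 (not isolated)
Conditions: Ti(OiPr)4 (20 mol %), (S)-BINOL (20 mol %), Et2O, −20 °C; then AcOH, THF/H2O, 0 °C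
Reagents that add atoms: none
Why: Catalytic asymmetric vinylogous Mukaiyama aldol: the Ti(OiPr)4/(S)-BINOL Lewis acid directs furan C5 to the Si face of the aldehyde through an open synclinal transition state that gives the threo (8R,9R) pair, and the butenolide formed locks the future 1(10)-alkene as Z.

Step 5
Reactants: 7 (R)-5-[(1R,2Z)-1-hydroxy-3-methyl-4-(triethylsilyloxy)but-2-en-1-yl]-4-methylfuran-2(5H)-one
Product: 8 (R)-5-[(1R,2Z)-1-(tert-butyldimethylsilyloxy)-3-methyl-4-(triethylsilyloxy)but-2-en-1-yl]-4-methylfuran-2(5H)-one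
Conditions: t-BuMe2SiOTf, 2,6-lutidine, CH2Cl2, −78 °C
Reagents that add atoms: tert-butyldimethylsilyl triflate, CC(C)(C)[Si](C)(C)OS(=O)(=O)C(F)(F)F
Why: Silyl triflate silylation of the hindered secondary alcohol; this robust ether later keeps O-8 from competing with O-6 in the lactonisation.

Step 6
Reactants: 8 (R)-5-[(1R,2Z)-1-(tert-butyldimethylsilyloxy)-3-methyl-4-(triethylsilyloxy)but-2-en-1-yl]-4-methylfuran-2(5H)-one; 9 angelic anhydride
Product: 11 (2Z,4R,5R,6Z)-5-(tert-butyldimethylsilyloxy)-1-[methoxy(methyl)amino]-3,7-dimethyl-1-oxo-8-(triethylsilyloxy)octa-2,6-dien-4-yl angelate, via hydroxy Weinreb amide 10 (not isolated)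
Conditions: AlMe3, MeNH(OMe)·HCl, CH2Cl2, 0 °C to rt; then pyridine, DMAP, 9, 0 °C to rt
Reagents that add atoms: N,O-dimethylhydroxylamine hydrochloride, CNOC.Cl
Why: Weinreb aminolysis opens the butenolide to the (Z)-γ-aluminoxy amide, which is O-acylated in the same flask by anhydride/DMAP (acyl transfer to an aluminium alkoxide, as in reductive acylation), so O-9 appears only as its angelate and cannot relactonise; C9 is not touched.

Step 7
Reactants: 11 (2Z,4R,5R,6Z)-5-(tert-butyldimethylsilyloxy)-1-[methoxy(methyl)amino]-3,7-dimethyl-1-oxo-8-(triethylsilyloxy)octa-2,6-dien-4-yl angelate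
Product: 12 (2Z,4R,5R,6Z)-5-(tert-butyldimethylsilyloxy)-3,7-dimethyl-1-oxo-8-(triethylsilyloxy)octa-2,6-dien-4-yl angelate
Conditions: Cp2Zr(H)Cl, THF, rt, 20 min
Reagents that add atoms: none
Why: Amide-to-aldehyde reduction by hydrozirconation of the amide carbonyl: the zirconated hemiaminal hydrolyses to the (Z)-enal while the angelate, the silyl ethers and the trisubstituted alkenes are inert.

Step 8
Reactants: 13 3-methylbut-2-enal
Product: 14 (E)-tert-butyldimethyl[(3-methylbuta-1,3-dien-1-yl)oxy]silane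
Conditions: t-BuMe2SiOTf, Et3N, CH2Cl2, 0 °C
Reagents that add atoms: tert-butyldimethylsilyl triflate, CC(C)(C)[Si](C)(C)OS(=O)(=O)C(F)(F)F
Why: γ-Deprotonation of the O-silylated enal gives the (E)-silyl dienol ether (silyl dienol ether formation).

Step 9
Reactants: 12 (2Z,4R,5R,6Z)-5-(tert-butyldimethylsilyloxy)-3,7-dimethyl-1-oxo-8-(triethylsilyloxy)octa-2,6-dien-4-yl angelate; 14 (E)-tert-butyldimethyl[(3-methylbuta-1,3-dien-1-yl)oxy]silane
Product: 15 (2E,5S,6Z,8R,9R,10Z)-9-(tert-butyldimethylsilyloxy)-5-hydroxy-3,7,11-trimethyl-1-oxo-12-(triethylsilyloxy)dodeca-2,6,10-trien-8-yl angelate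
Conditions: preformed B-phenyl oxazaborolidinone of N-tosyl-D-tryptophan (1.1 equiv), i-PrOH (1.2 equiv), EtCN, −78 °C
Reagents that add atoms: none
Why: Vinylogous Mukaiyama aldol promoted by a chiral boron Lewis acid: the γ-carbon of 14 adds to the Si face of the complexed (Z)-enal, which sets C2 as S, and the new 4,5-alkene is formed E.

Step 10
Reactants: 15 (2E,5S,6Z,8R,9R,10Z)-9-(tert-butyldimethylsilyloxy)-5-hydroxy-3,7,11-trimethyl-1-oxo-12-(triethylsilyloxy)dodeca-2,6,10-trien-8-yl angelate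
Product: 17 (1(10)Z,4E)-9β-angeloyloxy-8α-(tert-butyldimethylsilyloxy)germacra-1(10),4,11(13)-triene-2α,6α,12-triol, via macrocyclic triethylsilyl ether 16 (not isolated)
Conditions: Me2AlCl (3 equiv), CH2Cl2 (1 mM, syringe-pump addition of 15), −78 to −30 °C; then MeOH, PPTS, 0 °C to rt
Reagents that add atoms: none
Why: Proposed new method: a Me2AlCl-promoted intramolecular carbonyl-ene (Prins-type) macrocyclisation in which the 7(11)-alkene attacks the Lewis acid-activated C6 enal and a C13 methyl hydrogen passes to oxygen through a six-membered chair transition state, the non-enzymatic counterpart of the cation/alkene closure and proton loss of germacrene A synthase; the E-4,5-alkene rules out 6- and 7-membered alternatives, A(1,3) strain between C8-H and the cis C12 substituent exposes the C7 face anti to the silyloxy group, and the all-pseudo-equatorial chair places H6 and H7 anti, which gives 6α-OH and 7α-H (6R,7S here); the closest known chemistry is the Me2AlCl-promoted type 1 intramolecular ene reaction of unsaturated aldehydes and Lewis acid ene macrocyclisations of conjugated aldehydes to 12- and 14-membered rings; PPTS/MeOH then cleaves only the primary triethylsilyl ether.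

Step 11
Reactants: 17 (1(10)Z,4E)-9β-angeloyloxy-8α-(tert-butyldimethylsilyloxy)germacra-1(10),4,11(13)-triene-2α,6α,12-triol
Product: 20 (1(10)Z,4E)-9β-angeloyloxy-8α-(tert-butyldimethylsilyloxy)-2α-hydroxygermacra-1(10),4,11(13)-trien-12,6α-olide, via hydroxy enal 18 (not isolated), via lactol 19 (not isolated)
Conditions: TEMPO (20 mol %), PhI(OAc)2 (2.3 equiv), CH2Cl2, rt
Reagents that add atoms: none
Why: Oxoammonium (TEMPO) oxidation is selective for the primary allylic alcohol; the enal is captured by the only free γ-hydroxyl (O-6, since O-8 is silylated) and the lactol is oxidised on to the α-methylene-γ-lactone (oxidative lactonisation), with no change at C6 or C7.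

Step 12
Reactants: 20 (1(10)Z,4E)-9β-angeloyloxy-8α-(tert-butyldimethylsilyloxy)-2α-hydroxygermacra-1(10),4,11(13)-trien-12,6α-olide
Product: 21 (1(10)Z,4E)-9β-angeloyloxy-2α,8α-dihydroxygermacra-1(10),4,11(13)-trien-12,6α-olide (CNP0311662.1)
Conditions: HF·pyridine, pyridine, THF, 0 °C to rt
Reagents that add atoms: none
Why: Fluoride desilylation under weakly acidic conditions frees O-8 without 9-to-8 acyl migration or conjugate addition to the methylene lactone.

**Compound list**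
1 | 4-methylfuran-2(5H)-one | CC1=CC(=O)OC1 | starting material
2 | (Z)-4-hydroxy-N-methoxy-N,3-dimethylbut-2-enamide (present as its aluminium alkoxide) | CON(C)C(=O)/C=C(C)\CO | intermediate
3 | (Z)-N-methoxy-N,3-dimethyl-4-(triethylsilyloxy)but-2-enamide | CON(C)C(=O)/C=C(C)\CO[Si](CC)(CC)CC | intermediate
4 | (Z)-3-methyl-4-(triethylsilyloxy)but-2-enal | O=C/C=C(C)\CO[Si](CC)(CC)CC | intermediate
5 | 4-methyl-2-(trimethylsilyloxy)furan | Cc1coc(O[Si](C)(C)C)c1 | intermediate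
6 | (R)-4-methyl-5-[(1R,2Z)-3-methyl-4-(triethylsilyloxy)-1-(trimethylsilyloxy)but-2-en-1-yl]furan-2(5H)-one | CC1=CC(=O)O[C@H]1[C@H](O[Si](C)(C)C)/C=C(C)\CO[Si](CC)(CC)CC | intermediate
7 | (R)-5-[(1R,2Z)-1-hydroxy-3-methyl-4-(triethylsilyloxy)but-2-en-1-yl]-4-methylfuran-2(5H)-one | CC1=CC(=O)O[C@H]1[C@H](O)/C=C(C)\CO[Si](CC)(CC)CC | intermediate
8 | (R)-5-[(1R,2Z)-1-(tert-butyldimethylsilyloxy)-3-methyl-4-(triethylsilyloxy)but-2-en-1-yl]-4-methylfuran-2(5H)-one | CC1=CC(=O)O[C@H]1[C@H](O[Si](C)(C)C(C)(C)C)/C=C(C)\CO[Si](CC)(CC)CC | intermediate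
9 | angelic anhydride, (Z)-2-methylbut-2-enoic anhydride | C/C=C(/C)C(=O)OC(=O)/C(C)=C\C | starting material
10 | (2Z,4R,5R,6Z)-5-(tert-butyldimethylsilyloxy)-4-hydroxy-N-methoxy-N,3,7-trimethyl-8-(triethylsilyloxy)octa-2,6-dienamide (present as its aluminium alkoxide) | CON(C)C(=O)/C=C(C)\[C@@H](O)[C@H](O[Si](C)(C)C(C)(C)C)/C=C(C)\CO[Si](CC)(CC)CC | intermediate
11 | (2Z,4R,5R,6Z)-5-(tert-butyldimethylsilyloxy)-1-[methoxy(methyl)amino]-3,7-dimethyl-1-oxo-8-(triethylsilyloxy)octa-2,6-dien-4-yl angelate | CON(C)C(=O)/C=C(C)\[C@@H](OC(=O)/C(C)=C\C)[C@H](O[Si](C)(C)C(C)(C)C)/C=C(C)\CO[Si](CC)(CC)CC | intermediate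
12 | (2Z,4R,5R,6Z)-5-(tert-butyldimethylsilyloxy)-3,7-dimethyl-1-oxo-8-(triethylsilyloxy)octa-2,6-dien-4-yl angelate | O=C/C=C(C)\[C@@H](OC(=O)/C(C)=C\C)[C@H](O[Si](C)(C)C(C)(C)C)/C=C(C)\CO[Si](CC)(CC)CC | intermediate
13 | 3-methylbut-2-enal | CC(C)=CC=O | starting material
14 | (E)-tert-butyldimethyl[(3-methylbuta-1,3-dien-1-yl)oxy]silane | C=C(C)/C=C/O[Si](C)(C)C(C)(C)C | intermediate
15 | (2E,5S,6Z,8R,9R,10Z)-9-(tert-butyldimethylsilyloxy)-5-hydroxy-3,7,11-trimethyl-1-oxo-12-(triethylsilyloxy)dodeca-2,6,10-trien-8-yl angelate | O=C/C=C(\C)C[C@H](O)/C=C(C)\[C@@H](OC(=O)/C(C)=C\C)[C@H](O[Si](C)(C)C(C)(C)C)/C=C(C)\CO[Si](CC)(CC)CC | intermediate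
16 | (1(10)Z,4E)-9β-angeloyloxy-8α-(tert-butyldimethylsilyloxy)-12-(triethylsilyloxy)germacra-1(10),4,11(13)-triene-2α,6α-diol; (2S,6R,7S,8R,9R) | C=C(CO[Si](CC)(CC)CC)[C@H]1[C@H](O)/C=C(\C)C[C@H](O)/C=C(/C)[C@@H](OC(=O)/C(C)=C\C)[C@@H]1O[Si](C)(C)C(C)(C)C | intermediate
17 | (1(10)Z,4E)-9β-angeloyloxy-8α-(tert-butyldimethylsilyloxy)germacra-1(10),4,11(13)-triene-2α,6α,12-triol; (2S,6R,7S,8R,9R) | C=C(CO)[C@H]1[C@H](O)/C=C(\C)C[C@H](O)/C=C(/C)[C@@H](OC(=O)/C(C)=C\C)[C@@H]1O[Si](C)(C)C(C)(C)C | intermediate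
18 | (1(10)Z,4E)-9β-angeloyloxy-8α-(tert-butyldimethylsilyloxy)-2α,6α-dihydroxygermacra-1(10),4,11(13)-trien-12-al | C=C(C=O)[C@H]1[C@H](O)/C=C(\C)C[C@H](O)/C=C(/C)[C@@H](OC(=O)/C(C)=C\C)[C@@H]1O[Si](C)(C)C(C)(C)C | intermediate
19 | 12-lactol of 18 closed on O-6 (both C12 epimers) | C=C1C(O)O[C@@H]2/C=C(\C)C[C@H](O)/C=C(/C)[C@@H](OC(=O)/C(C)=C\C)[C@H](O[Si](C)(C)C(C)(C)C)[C@@H]12 | intermediate
20 | (1(10)Z,4E)-9β-angeloyloxy-8α-(tert-butyldimethylsilyloxy)-2α-hydroxygermacra-1(10),4,11(13)-trien-12,6α-olide; (2S,6R,7S,8R,9R) | C=C1C(=O)O[C@@H]2/C=C(\C)C[C@H](O)/C=C(/C)[C@@H](OC(=O)/C(C)=C\C)[C@H](O[Si](C)(C)C(C)(C)C)[C@@H]12 | intermediate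
21 | (1(10)Z,4E)-9β-angeloyloxy-2α,8α-dihydroxygermacra-1(10),4,11(13)-trien-12,6α-olide; (2S,6R,7R,8R,9R) | C=C1C(=O)O[C@@H]2/C=C(\C)C[C@H](O)/C=C(/C)[C@@H](OC(=O)/C(C)=C\C)[C@H](O)[C@@H]12 | target

**Step count and risks**

Total steps: 12. Longest linear sequence: 10 (steps 1, 2, 4, 5, 6, 7, 9, 10, 11, 12).

Most likely to fail, first: step 10, the carbonyl-ene macrocyclisation. The 7(11)-alkene carries two allylic oxygens and a 10-membered ring must close, so the alkene may simply not react with the enal. The fallback replaces the C–H ene donor by an allylchromium and sets out from 12. SeO2 (cat.) with t-BuOOH in CH2Cl2 oxidises only the C13 methyl, because the other two alkenes are conjugated to carbonyls and this oxidation is E-selective, and gives (2Z,4R,5R,6Z)-5-(tert-butyldimethylsilyloxy)-7-(hydroxymethyl)-3-methyl-1-oxo-8-(triethylsilyloxy)octa-2,6-dien-4-yl angelate F1. CBr4/PPh3 converts it into the allylic bromide, (2Z,4R,5R,6E)-7-(bromomethyl)-5-(tert-butyldimethylsilyloxy)-3-methyl-1-oxo-8-(triethylsilyloxy)octa-2,6-dien-4-yl angelate F2. The aldol of step 9 with 14 then gives (2E,5S,6Z,8R,9R,10E)-11-(bromomethyl)-9-(tert-butyldimethylsilyloxy)-5-hydroxy-3,7-dimethyl-1-oxo-12-(triethylsilyloxy)dodeca-2,6,10-trien-8-yl angelate F3. CrCl2 in THF at high dilution closes C6–C7 by an intramolecular Nozaki–Hiyama–Kishi allylation (γ-attack through a chair, anti) and comes back to the route at 16.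

Second: step 9, the reagent-controlled vinylogous aldol on a hindered, β,β-disubstituted (Z)-enal, where rate and C2 selectivity are uncertain. The fallback gives up reagent control and sets out from 12 and 14. BF3·OEt2 in CH2Cl2 at −78 °C gives 15 together with its separable C2 epimer, (2E,5R,6Z,8R,9R,10Z)-9-(tert-butyldimethylsilyloxy)-5-hydroxy-3,7,11-trimethyl-1-oxo-12-(triethylsilyloxy)dodeca-2,6,10-trien-8-yl angelate F4. F4 is inverted by a Mitsunobu reaction (4-nitrobenzoic acid, DIAD, PPh3) to (2E,5S,6Z,8R,9R,10Z)-9-(tert-butyldimethylsilyloxy)-3,7,11-trimethyl-5-(4-nitrobenzoyloxy)-1-oxo-12-(triethylsilyloxy)dodeca-2,6,10-trien-8-yl angelate F5. Mild methanolysis (Et3N, MeOH) of the activated ester comes back to the route at 15.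

Third: step 6, where acylation of the hindered aluminium alkoxide may be slow and the hydroxy amide may relactonise. The fallback masks the aldehyde instead of the acid and sets out from 8. i-Bu2AlH at −78 °C gives the lactol, (5R)-5-[(1R,2Z)-1-(tert-butyldimethylsilyloxy)-3-methyl-4-(triethylsilyloxy)but-2-en-1-yl]-4-methyl-2,5-dihydrofuran-2-ol F6. Me2NNH2 with MgSO4 opens it to the hydroxy hydrazone, (1E,2Z,4R,5R,6Z)-5-(tert-butyldimethylsilyloxy)-1-(2,2-dimethylhydrazinylidene)-3,7-dimethyl-8-(triethylsilyloxy)octa-2,6-dien-4-ol F7. Acylation with 9 and DMAP gives its angelate, (1E,2Z,4R,5R,6Z)-5-(tert-butyldimethylsilyloxy)-1-(2,2-dimethylhydrazinylidene)-3,7-dimethyl-8-(triethylsilyloxy)octa-2,6-dien-4-yl angelate F8. Hydrazone exchange with aqueous glyoxylic acid in THF comes back to the route at 12.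

**Further compounds**
F1 | step 10 | (2Z,4R,5R,6Z)-5-(tert-butyldimethylsilyloxy)-7-(hydroxymethyl)-3-methyl-1-oxo-8-(triethylsilyloxy)octa-2,6-dien-4-yl angelate | O=C/C=C(C)\[C@@H](OC(=O)/C(C)=C\C)[C@H](O[Si](C)(C)C(C)(C)C)/C=C(CO)\CO[Si](CC)(CC)CC
F2 | step 10 | (2Z,4R,5R,6E)-7-(bromomethyl)-5-(tert-butyldimethylsilyloxy)-3-methyl-1-oxo-8-(triethylsilyloxy)octa-2,6-dien-4-yl angelate | O=C/C=C(C)\[C@@H](OC(=O)/C(C)=C\C)[C@H](O[Si](C)(C)C(C)(C)C)/C=C(CBr)\CO[Si](CC)(CC)CC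
F3 | step 10 | (2E,5S,6Z,8R,9R,10E)-11-(bromomethyl)-9-(tert-butyldimethylsilyloxy)-5-hydroxy-3,7-dimethyl-1-oxo-12-(triethylsilyloxy)dodeca-2,6,10-trien-8-yl angelate | O=C/C=C(\C)C[C@H](O)/C=C(C)\[C@@H](OC(=O)/C(C)=C\C)[C@H](O[Si](C)(C)C(C)(C)C)/C=C(CBr)\CO[Si](CC)(CC)CC
F4 | step 9 | (2E,5R,6Z,8R,9R,10Z)-9-(tert-butyldimethylsilyloxy)-5-hydroxy-3,7,11-trimethyl-1-oxo-12-(triethylsilyloxy)dodeca-2,6,10-trien-8-yl angelate | O=C/C=C(\C)C[C@@H](O)/C=C(C)\[C@@H](OC(=O)/C(C)=C\C)[C@H](O[Si](C)(C)C(C)(C)C)/C=C(C)\CO[Si](CC)(CC)CC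
F5 | step 9 | (2E,5S,6Z,8R,9R,10Z)-9-(tert-butyldimethylsilyloxy)-3,7,11-trimethyl-5-(4-nitrobenzoyloxy)-1-oxo-12-(triethylsilyloxy)dodeca-2,6,10-trien-8-yl angelate | O=C/C=C(\C)C[C@H](OC(=O)c1ccc(cc1)[N+](=O)[O-])/C=C(C)\[C@@H](OC(=O)/C(C)=C\C)[C@H](O[Si](C)(C)C(C)(C)C)/C=C(C)\CO[Si](CC)(CC)CC
F6 | step 6 | (5R)-5-[(1R,2Z)-1-(tert-butyldimethylsilyloxy)-3-methyl-4-(triethylsilyloxy)but-2-en-1-yl]-4-methyl-2,5-dihydrofuran-2-ol | CC1=CC(O)O[C@H]1[C@H](O[Si](C)(C)C(C)(C)C)/C=C(C)\CO[Si](CC)(CC)CC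
F7 | step 6 | (1E,2Z,4R,5R,6Z)-5-(tert-butyldimethylsilyloxy)-1-(2,2-dimethylhydrazinylidene)-3,7-dimethyl-8-(triethylsilyloxy)octa-2,6-dien-4-ol | CN(C)/N=C/C=C(C)\[C@@H](O)[C@H](O[Si](C)(C)C(C)(C)C)/C=C(C)\CO[Si](CC)(CC)CC
F8 | step 6 | (1E,2Z,4R,5R,6Z)-5-(tert-butyldimethylsilyloxy)-1-(2,2-dimethylhydrazinylidene)-3,7-dimethyl-8-(triethylsilyloxy)octa-2,6-dien-4-yl angelate | CN(C)/N=C/C=C(C)\[C@@H](OC(=O)/C(C)=C\C)[C@H](O[Si](C)(C)C(C)(C)C)/C=C(C)\CO[Si](CC)(CC)CC
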